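**Plan**

Numbering follows isochroman-1-one, C1(=O)–O2–C3–C4–C4a…C8a, with ring A the benzene and ring B the lactone. Cuts, in retrosynthetic order: C8–O (back to C8–B); C4a–C8a, C5–C6 and C7–C8 together; C8–B; the ester bond C1–O2; C3–C4; the C3′=C4′ alkene of the side chain.
Enabling feature: C5, C6 and C7 of ring A carry only hydrogen, and C4a and C8a are bridged by the chain C4–C3–O2–C1 of ring B. Ring A is therefore the sum of acetylene (C6, C7), a terminal alkyne (C4a, C5) and a propiolate alkyne (C8a, C8) tied together by the future lactone, and its one substituent, the C8 oxygen, travels as boron.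
Forward: a C18 dienal is built from a C14 aldehyde and a C4 phosphonate, three carbons are added as a propargyl unit, the alcohol is acylated and the propiolate terminus is borylated. Ring B then closes at the metallacycle stage and ring A on uptake of acetylene, both in one flask, and C–B oxidation ends the route.
Stereochemistry: the E,E-diene comes from the olefination (one alkene made, one brought in by the phosphonate). C3 (R), the only stereocentre, comes from a chiral-phosphoric-acid-catalysed allenylboration of the dienal and is not touched again.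

Key step: step 7

Assumption: the sense of induction of (R)-TRIP known for aryl and alkenyl aldehydes (C–C bond formation on the Re face) is taken to hold for the C18 dienal. If it were reversed, the (S)-acid would be used and nothing else would change.

**Step 1**
Reactants: 1 tetradecanal; 2 triethyl 4-phosphonocrotonate
Product: 3 ethyl (2E,4E)-octadeca-2,4-dienoate
Conditions: LiN(SiMe3)2, THF, −78 °C → rt
Reagents that add atoms: none
Why: Vinylogous Horner–Wadsworth–Emmons olefination, in which the ester-stabilised phosphonate anion attacks the unhindered aldehyde through the carbon next to phosphorus and the reversible addition funnels to the E alkene, so that the new C4=C5 bond should be E, the C2=C3 bond keeps the E geometry of 2, and any 4Z isomer can be removed by chromatography.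

**Step 2**
Reactants: 3 ethyl (2E,4E)-octadeca-2,4-dienoate
Product: 4 (2E,4E)-octadeca-2,4-dien-1-ol
Conditions: i-Bu2AlH, CH2Cl2, −78 → 0 °C; aq. potassium sodium tartrate
Reagents that add atoms: none
Why: Standard 1,2-reduction of a conjugated ester with i-Bu2AlH, which delivers two hydrides to the carbonyl carbon and leaves the diene and its geometry alone.

**Step 3**
Reactants: 4 (2E,4E)-octadeca-2,4-dien-1-ol
Product: 5 (2E,4E)-octadeca-2,4-dienal
Conditions: activated MnO2, CH2Cl2, rt
Reagents that add atoms: none
Why: Allylic alcohol oxidation on activated MnO2, a neutral heterogeneous oxidant that is selective for allylic and dienylic carbinols, stops at the aldehyde and does not isomerise the E,E-diene.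

**Step 4**
Reactants: 5 (2E,4E)-octadeca-2,4-dienal; 6 allenylboronic acid pinacol ester
Product: 8 (4R,5E,7E)-henicosa-5,7-dien-1-yn-4-ol, via O-pinacolboryl ether 7 (not isolated)
Conditions: (R)-TRIP [(R)-3,3′-bis(2,4,6-triisopropylphenyl)-1,1′-binaphthalene-2,2′-diyl hydrogen phosphate] (10–20 mol %), 4 Å MS, toluene, −20 °C; aq. NaHCO3
Reagents that add atoms: none
Why: Chiral-phosphoric-acid-catalysed asymmetric propargylation (allenylboration), for which enals are established substrates: 6 adds through a closed six-membered SE2′ transition state that transposes the allene into the propargyl group, while the acid hydrogen-bonds to a boronate oxygen and to the formyl hydrogen and its triisopropylphenyl walls leave only the Re face of the aldehyde open, which sets C4 as R; borate 7 is cleaved on aqueous work-up.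

**Step 5**
Reactants: 8 (4R,5E,7E)-henicosa-5,7-dien-1-yn-4-ol; 9 propiolic acid
Product: 10 (4R,5E,7E)-henicosa-5,7-dien-1-yn-4-yl prop-2-ynoate
Conditions: DCC, DMAP (5 mol %), CH2Cl2, −20 → 0 °C
Reagents that add atoms: none
Why: Steglich esterification, a routine way to make propiolates of secondary alcohols; the bond formed is acyl C–O, so the C4–O bond and the R configuration are retained, and the low temperature and small amount of DMAP hold back conjugate addition to the propiolate.

**Step 6**
Reactants: 10 (4R,5E,7E)-henicosa-5,7-dien-1-yn-4-yl prop-2-ynoate; 11 2-isopropoxy-4,4,5,5-tetramethyl-1,3,2-dioxaborolane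
Product: 14 (4R,5E,7E)-henicosa-5,7-dien-1-yn-4-yl 3-(4,4,5,5-tetramethyl-1,3,2-dioxaborolan-2-yl)prop-2-ynoate, via lithium acetylide 12 (not isolated), via lithium alkynylborate 13 (not isolated)
Conditions: LiN(SiMe3)2 (1.0 equiv), THF, −78 °C; 11, −78 °C; HCl·Et2O (1.0 equiv), −78 °C → rt; filtration under Ar, evaporation, used crude
Reagents that add atoms: none
Why: Deprotonation–borylation of a terminal alkyne, the standard route to 1-alkynyl pinacol boronates: LiN(SiMe3)2 removes the propiolate C–H, which is more acidic than the alkyl-alkyne C–H by several pK units, but is too weak a base to metalate the other terminus, lithiated propiolate esters persist at −78 °C, capture by 11 gives borate 13, and anhydrous HCl takes off isopropoxide without water, so that the hydrolytically labile 14 needs only filtration and evaporation and C4 is untouched.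

**Step 7**
Reactants: 14 (4R,5E,7E)-henicosa-5,7-dien-1-yn-4-yl 3-(4,4,5,5-tetramethyl-1,3,2-dioxaborolan-2-yl)prop-2-ynoate; 15 acetylene
Product: 17 (3R)-3-[(1E,3E)-heptadeca-1,3-dien-1-yl]-8-(4,4,5,5-tetramethyl-1,3,2-dioxaborolan-2-yl)isochroman-1-one, via rhodacyclopentadiene 16 (not isolated)
Conditions: RhCl(PPh3)3 (5–10 mol %), 15 (1 atm, solution kept saturated), dry toluene, rt → 40 °C, 14 added by syringe pump
Reagents that add atoms: none
Why: RhCl(PPh3)3 sheds a phosphine, binds both alkynes of 14 and couples them oxidatively to rhodacyclopentadiene 16 of trivalent rhodium, which makes C4a–C8a and so closes ring B as a six-membered lactone fused to the metallacycle (intramolecular alkyne–alkyne coupling across the four-atom tether C4–C3–O2–C1). Acetylene 15 then inserts into a Rh–C bond and reductive elimination completes C5–C6 and C7–C8, closing ring A as a benzene in a formal [2+2+2] cycloaddition and returning monovalent rhodium. The closest known reactions are the RhCl(PPh3)3-catalysed crossed cyclotrimerizations of ester-tethered diynes with acetylene gas to benzo-fused lactones and the cyclotrimerizations of diynes that bear a pinacol boronate on an alkyne terminus. No stereocentre is created, and C3 lies outside the reacting atoms under neutral conditions, so the R configuration from step 4 is carried through. Regiochemistry raises no question because 15 is symmetric and the tether places boron on C8 next to C8a; the chemoselectivity needed, cross-trimerization ahead of diyne self-condensation and ahead of rhodium-mediated [4+2] addition of the boryl alkyne to the neighbouring diene, rests on slow addition of 14 into acetylene-saturated toluene, on the much stronger binding of alkynes than of an internal E,E-diene, and on a non-polar medium near room temperature in which diene–yne cycloaddition with this catalyst is slow. Anhydrous, aprotic conditions keep the C(sp)–B bond intact until it has become the robust aryl C–B bond.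

**Step 8**
Reactants: 17 (3R)-3-[(1E,3E)-heptadeca-1,3-dien-1-yl]-8-(4,4,5,5-tetramethyl-1,3,2-dioxaborolan-2-yl)isochroman-1-one
Product: 19 (3R)-8-hydroxy-3-[(1E,3E)-heptadeca-1,3-dien-1-yl]isochroman-1-one, via aryl borate 18 (not isolated)
Conditions: NaBO3·4H2O, THF/H2O (1:1), rt; aq. NH4Cl
Reagents that add atoms: sodium perborate tetrahydrate, O.O.O.O.[Na+].[O-]OB=O
Why: Ipso-oxidation of an arylboronic ester: the peroxoborate anion adds to boron, the aryl group migrates from boron to oxygen to give borate 18, which water cleaves, and this nucleophilic oxidant attacks neither the diene nor, in the short time needed at room temperature, the lactone, so that C3 and both alkenes reach 19 unchanged.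

**Compound list**

1 | tetradecanal | CCCCCCCCCCCCCC=O | starting material
2 | triethyl 4-phosphonocrotonate | CCOC(=O)/C=C/CP(=O)(OCC)OCC | starting material
3 | ethyl (2E,4E)-octadeca-2,4-dienoate | CCCCCCCCCCCCC/C=C/C=C/C(=O)OCC | intermediate
4 | (2E,4E)-octadeca-2,4-dien-1-ol | CCCCCCCCCCCCC/C=C/C=C/CO | intermediate
5 | (2E,4E)-octadeca-2,4-dienal | CCCCCCCCCCCCC/C=C/C=C/C=O | intermediate
6 | allenylboronic acid pinacol ester, 2-(propa-1,2-dien-1-yl)-4,4,5,5-tetramethyl-1,3,2-dioxaborolane | C=C=CB1OC(C)(C)C(C)(C)O1 | starting material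
7 | 2-{[(4R,5E,7E)-henicosa-5,7-dien-1-yn-4-yl]oxy}-4,4,5,5-tetramethyl-1,3,2-dioxaborolane | CCCCCCCCCCCCC/C=C/C=C/[C@H](OB1OC(C)(C)C(C)(C)O1)CC#C | intermediate
8 | (4R,5E,7E)-henicosa-5,7-dien-1-yn-4-ol | CCCCCCCCCCCCC/C=C/C=C/[C@H](O)CC#C | intermediate
9 | propiolic acid | C#CC(=O)O | starting material
10 | (4R,5E,7E)-henicosa-5,7-dien-1-yn-4-yl prop-2-ynoate | CCCCCCCCCCCCC/C=C/C=C/[C@H](OC(=O)C#C)CC#C | intermediate
11 | 2-isopropoxy-4,4,5,5-tetramethyl-1,3,2-dioxaborolane | CC(C)OB1OC(C)(C)C(C)(C)O1 | starting material
12 | (4R,5E,7E)-henicosa-5,7-dien-1-yn-4-yl 3-lithioprop-2-ynoate | CCCCCCCCCCCCC/C=C/C=C/[C@H](OC(=O)C#C[Li])CC#C | intermediate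
13 | lithium alkynyl(isopropoxy)(pinacolato)borate derived from 12 and 11 | CCCCCCCCCCCCC/C=C/C=C/[C@H](OC(=O)C#C[B-]1(OC(C)C)OC(C)(C)C(C)(C)O1)CC#C.[Li+] | intermediate
14 | (4R,5E,7E)-henicosa-5,7-dien-1-yn-4-yl 3-(4,4,5,5-tetramethyl-1,3,2-dioxaborolan-2-yl)prop-2-ynoate | CCCCCCCCCCCCC/C=C/C=C/[C@H](OC(=O)C#CB1OC(C)(C)C(C)(C)O1)CC#C | intermediate
15 | acetylene | C#C | starting material
16 | rhodacyclopentadiene of trivalent rhodium fused to ring B, chlororhodium bridging C5 and C8 (PPh3 ligands left out of the SMILES) | CCCCCCCCCCCCC/C=C/C=C/[C@H]1CC2=C[Rh](Cl)C(B3OC(C)(C)C(C)(C)O3)=C2C(=O)O1 | intermediate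
17 | (3R)-3-[(1E,3E)-heptadeca-1,3-dien-1-yl]-8-(4,4,5,5-tetramethyl-1,3,2-dioxaborolan-2-yl)isochroman-1-one | CCCCCCCCCCCCC/C=C/C=C/[C@H]1Cc2cccc(B3OC(C)(C)C(C)(C)O3)c2C(=O)O1 | intermediate
18 | (3R)-3-[(1E,3E)-heptadeca-1,3-dien-1-yl]-8-[(4,4,5,5-tetramethyl-1,3,2-dioxaborolan-2-yl)oxy]isochroman-1-one | CCCCCCCCCCCCC/C=C/C=C/[C@H]1Cc2cccc(OB3OC(C)(C)C(C)(C)O3)c2C(=O)O1 | intermediate
19 | (3R)-8-hydroxy-3-[(1E,3E)-heptadeca-1,3-dien-1-yl]isochroman-1-one (CNP0165705.1) | CCCCCCCCCCCCC/C=C/C=C/[C@H]1Cc2cccc(O)c2C(=O)O1 | target

Total step count: 8. Longest linear sequence: 8 steps (1 → 19).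

**Steps most likely to fail**

**Step 6.**
- What may go wrong: protonolysis of the electron-poor C(sp)–B bond during the acid quench or the concentration, incomplete capture of the stabilised acetylide by 11, or partial metalation at the other alkyne terminus.
- Fallback: boron is brought in only after the rings exist.
- Setting out from 10, cyclotrimerization with 15 under the conditions of step 7 should give (3R)-3-[(1E,3E)-heptadeca-1,3-dien-1-yl]isochroman-1-one F1.
- Carbonyl-directed ortho C–H borylation ([Ir(OMe)(cod)]2, P[3,5-(CF3)2C6H3]3, B2pin2, octane, 80 °C) is a known reaction of benzoate esters. It should functionalise C8, the only aromatic C–H beside the lactone carbonyl, and the sequence rejoins the route at 17.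
- Hydroboration of the diene by the borane formed in this reaction is the point to watch.

**Step 7.**
- What may go wrong: self-condensation of the diyne, sluggish closure because the ester prefers its extended conformer, rhodium-mediated addition of the alkyne to the diene, or ionisation of the dienylic C–O bond at the metal with erosion of configuration.
- Fallback: ring A is made by Diels–Alder addition and aromatisation, and ring B by lactonisation, setting out from 8.
- Silylation (t-BuMe2SiCl, imidazole, DMF) should give (4R,5E,7E)-4-(tert-butyldimethylsilyloxy)henicosa-5,7-dien-1-yne F2.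
- Metalation with n-BuLi and trapping with ClCO2Me should give methyl (5R,6E,8E)-5-(tert-butyldimethylsilyloxy)docosa-6,8-dien-2-ynoate F3.
- The diene partner, 1-methoxy-1-(trimethylsilyloxy)buta-1,3-diene F4, is made from methyl crotonate with LiN(i-Pr)2 and Me3SiCl.
- Heating F3 with F4 in toluene should give, with the nucleophilic diene terminus bonding to the β-carbon of the ynoate, methyl 2-[(2R,3E,5E)-2-(tert-butyldimethylsilyloxy)nonadeca-3,5-dien-1-yl]-6-methoxy-6-(trimethylsilyloxy)cyclohexa-1,4-diene-1-carboxylate F5.
- F5 loses methanol and, on mild acidic work-up, the trimethylsilyl group to give methyl 2-hydroxy-6-[(2R,3E,5E)-2-(tert-butyldimethylsilyloxy)nonadeca-3,5-dien-1-yl]benzoate F6.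
- Bu4NF in THF then frees the secondary alkoxide, which closes ring B onto the methyl ester, and the sequence comes back at 19.

**Step 4.**
- What may go wrong: insufficient facial selectivity with a long-chain dienal, or slow turnover at the low temperature.
- Fallback: racemic addition followed by enzymatic kinetic resolution, setting out from 5.
- Barbier propargylation (Zn, propargyl bromide, THF/aq. NH4Cl) should give racemic (5E,7E)-henicosa-5,7-dien-1-yn-4-ol F7.
- Candida antarctica lipase B with vinyl acetate in hexane should acylate the enantiomer that has the large dienyl chain and the medium propargyl group in the favoured arrangement. This gives (4R,5E,7E)-henicosa-5,7-dien-1-yn-4-yl acetate F8 and leaves (4S,5E,7E)-henicosa-5,7-dien-1-yn-4-ol F9.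
- After chromatographic separation, methanolysis of F8 (K2CO3, MeOH) returns to the route at 8.

**Further compounds**

F1 | step 6 | (3R)-3-[(1E,3E)-heptadeca-1,3-dien-1-yl]isochroman-1-one | CCCCCCCCCCCCC/C=C/C=C/[C@H]1Cc2ccccc2C(=O)O1
F2 | step 7 | (4R,5E,7E)-4-(tert-butyldimethylsilyloxy)henicosa-5,7-dien-1-yne | CCCCCCCCCCCCC/C=C/C=C/[C@H](O[Si](C)(C)C(C)(C)C)CC#C
F3 | step 7 | methyl (5R,6E,8E)-5-(tert-butyldimethylsilyloxy)docosa-6,8-dien-2-ynoate | CCCCCCCCCCCCC/C=C/C=C/[C@H](O[Si](C)(C)C(C)(C)C)CC#CC(=O)OC
F4 | step 7 | 1-methoxy-1-(trimethylsilyloxy)buta-1,3-diene | C=CC=C(OC)O[Si](C)(C)C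
F5 | step 7 | methyl 2-[(2R,3E,5E)-2-(tert-butyldimethylsilyloxy)nonadeca-3,5-dien-1-yl]-6-methoxy-6-(trimethylsilyloxy)cyclohexa-1,4-diene-1-carboxylate (both configurations at C6) | CCCCCCCCCCCCC/C=C/C=C/[C@H](O[Si](C)(C)C(C)(C)C)CC1=C(C(=O)OC)C(OC)(O[Si](C)(C)C)C=CC1
F6 | step 7 | methyl 2-hydroxy-6-[(2R,3E,5E)-2-(tert-butyldimethylsilyloxy)nonadeca-3,5-dien-1-yl]benzoate | CCCCCCCCCCCCC/C=C/C=C/[C@H](O[Si](C)(C)C(C)(C)C)Cc1cccc(O)c1C(=O)OC
F7 | step 4 | racemic (5E,7E)-henicosa-5,7-dien-1-yn-4-ol | CCCCCCCCCCCCC/C=C/C=C/C(O)CC#C
F8 | step 4 | (4R,5E,7E)-henicosa-5,7-dien-1-yn-4-yl acetate | CCCCCCCCCCCCC/C=C/C=C/[C@H](OC(C)=O)CC#C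
F9 | step 4 | (4S,5E,7E)-henicosa-5,7-dien-1-yn-4-ol | CCCCCCCCCCCCC/C=C/C=C/[C@@H](O)CC#C
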